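Both halves are one C15 seco-cadinane unit at two oxidation levels: the butenolide half is the dehydrated hydroxy-lactone half, so a single ring synthesis serves both, and a late tertiary esterification joins them. In the hydroxy-lactone cyclohexane the C5H2–C6H2 edge lies between isopropyl-bearing C4 and the oxygenated quaternary C1; read with C1 as a ketone and the lactone carbonyl on C2 as an ester, this edge is the enone C=C of a Robinson-type retron. The key step is an organocatalytic Michael/aldol-condensation domino: isovaleraldehyde adds to an acyclic alkylidene acetoacetate (C3–C4, trans stereo-pair), then the acetyl methyl closes the ring onto the aldehyde carbon (C5–C6).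

Key step: step 2

Remark on numbering (both halves): C1 = ring carbon bearing the lactone CH2O (C7); C2 = ring carbon bearing the lactone C=O; C3 = side-chain carbon; C4 = isopropyl carbon; C5, C6 = ring methylenes.
Assumption: 3 is used as its E/Z mixture (the geometry is lost in the Michael step), and the β-keto esters 5–7 are drawn as keto tautomers with C2 in the equilibrated trans configuration.

Step 1
Reactants: 1 methyl acetoacetate; 2 2,2-dimethoxyacetaldehyde
Product: 3 methyl 2-acetyl-4,4-dimethoxybut-2-enoate
Conditions: piperidine (cat.), AcOH (cat.), MgSO4, CH2Cl2, 0 °C to rt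
Reagents that add atoms: none
Why: Knoevenagel condensation of the active methylene of 1 with the non-enolisable aldehyde 2 should give the doubly activated alkene; no stereocentre is formed.

Step 2
Reactants: 3 methyl 2-acetyl-4,4-dimethoxybut-2-enoate; 4 3-methylbutanal
Product: 6 methyl (1S,5S,6R)-6-(dimethoxymethyl)-2-oxo-5-isopropylcyclohex-3-ene-1-carboxylate, via Michael adduct 5 (not isolated)
Conditions: (S)-2-[diphenyl(trimethylsilyloxy)methyl]pyrrolidine (10 mol%), PhCO2H (10 mol%), toluene, 0 °C to rt; excess 4 evaporated; then pyrrolidine, AcOH (20 mol% each), toluene, 40 °C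
Reagents that add atoms: none
Why: The (S)-amine condenses with 4 to an E-enamine whose face opposite the diphenyl(silyloxy)methyl group adds to C3 of 3 through an acyclic synclinal transition state and gives, after hydrolysis, the syn keto aldehyde 5 (C3–C4 bond); pyrrolidinium acetate then mediates the intramolecular aldol condensation in which the acetyl CH3 (C6), as enol or enamine, attacks the aldehyde carbon C5 and water is lost to the conjugated enone. The closest known reactions are the diarylprolinol silyl ether catalysed Michael additions of aldehydes to nitroalkenes and alkylidene 1,3-dicarbonyls, and the amine- or acid-promoted cyclisation of acetoacetate-derived 5-oxoaldehydes to cyclohexenones (Robinson-type annulation). The carbocycle closes in the 6-(enolendo)-exo-trig aldol mode. C4 should be set by catalyst shielding of one enamine face (R in 5, as in the nitroalkene additions of the same catalyst), C3 by the relative topicity of the synclinal transition state (the syn adduct maps onto the trans C3/C4 ring relationship), and C2, the α-carbon of a β-keto ester, by equilibration trans to the C3 substituent. The step needs C-cyclisation by the methyl carbon and not O-cyclisation of the keto-ester enol onto the aldehyde; the hemiacetal is reversible, only the aldol path is made irreversible by dehydration, and the other carbon nucleophiles (C2, C4) could close only four-membered rings. Epimerisation of C4 through the dienol would be harmless because the trans arrangement is also the thermodynamic one.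

Step 3
Reactants: 6 methyl (1S,5S,6R)-6-(dimethoxymethyl)-2-oxo-5-isopropylcyclohex-3-ene-1-carboxylate
Product: 7 methyl (1S,2R,3R)-2-(dimethoxymethyl)-6-oxo-3-isopropylcyclohexane-1-carboxylate
Conditions: H2 (1 atm), 10% Pd/C, EtOAc, rt
Reagents that add atoms: none
Why: Heterogeneous catalytic hydrogenation should reduce only the disubstituted enone C5=C6 bond, turning the ring-closing bond into the CH2–CH2 edge; no stereocentre is created and acetal, ketone and ester should survive.

Step 4
Reactants: 7 methyl (1S,2R,3R)-2-(dimethoxymethyl)-6-oxo-3-isopropylcyclohexane-1-carboxylate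
Product: 8 methyl (1S,2R,3R)-2-(dimethoxymethyl)-6-methylidene-3-isopropylcyclohexane-1-carboxylate
Conditions: Zn, CH2Br2, TiCl4, THF/CH2Cl2, 0 °C to rt
Reagents that add atoms: dibromomethane BrCBr
Why: Takai–Lombardo methylenation uses a non-basic zinc/titanium methylene reagent that should methylenate the enolisable ketone without touching the ester or epimerising C2; no new stereocentre.

Step 5
Reactants: 8 methyl (1S,2R,3R)-2-(dimethoxymethyl)-6-methylidene-3-isopropylcyclohexane-1-carboxylate
Product: 11 (3aS,4R,5R,7aS)-7a-hydroxy-3-oxo-5-isopropyloctahydro-2-benzofuran-4-carbaldehyde, via diol ester 9 (not isolated), via lactone acetal 10 (not isolated)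
Conditions: OsO4 (2 mol%), N-methylmorpholine N-oxide, acetone/H2O, rt; then 1 M HCl, THF, rt
Reagents that add atoms: osmium tetroxide O=[Os](=O)(=O)=O (reoxidised by N-methylmorpholine N-oxide C[N+]1([O-])CCOCC1); water O
Why: Upjohn dihydroxylation should occur from the equatorial direction of the all-equatorial chair (away from the axial hydrogens at C3 and C5), which sets C1 with the tertiary OH equatorial and the CH2OH axial and cis to the C2 ester; acid then closes the cis-fused γ-lactone (5-exo-trig acyl substitution) and hydrolyses the dimethyl acetal to the aldehyde.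

Step 6
Reactants: 12 allyl diethylphosphonoacetate; 13 formaldehyde (as paraformaldehyde); 14 (4-methoxyphenyl)methanol
Product: 15 allyl 2-(diethoxyphosphoryl)-3-[(4-methoxyphenyl)methoxy]propanoate
Conditions: (CH2O)n, 14 (3 equiv), piperidine (10 mol%), toluene, 80 °C
Reagents that add atoms: none
Why: Knoevenagel condensation of the phosphonoacetate with formaldehyde gives the 2-phosphonoacrylate, which should be trapped in situ by oxa-Michael addition of 14 (the alcohol-trapping variant of the standard 2-phosphonoacrylate preparation); the stereocentre is racemic and disappears in step 7.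

Step 7
Reactants: 11 (3aS,4R,5R,7aS)-7a-hydroxy-3-oxo-5-isopropyloctahydro-2-benzofuran-4-carbaldehyde; 15 allyl 2-(diethoxyphosphoryl)-3-[(4-methoxyphenyl)methoxy]propanoate
Product: 16 hydroxy-lactone monomer (allyl ester and PMB ether)
Conditions: LiCl, iPr2NEt, MeCN, rt
Reagents that add atoms: none
Why: Horner–Wadsworth–Emmons olefination under Masamune–Roush conditions should give the trisubstituted enoate with the ring trans to the carboxyl (E), the usual outcome for α-substituted phosphonoacetates, while the mild amine base spares the β-hydroxy lactone.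

Step 8
Reactants: 16 hydroxy-lactone monomer (allyl ester and PMB ether)
Product: 18 butenolide monomer allyl ester, via tertiary mesylate 17 (not isolated)
Conditions: MsCl, Et3N, CH2Cl2, 0 °C to rt
Reagents that add atoms: none
Why: Sulfene mesylation of the tertiary alcohol followed by E1cB elimination through the acidic lactone α-hydrogen at C2 should give the tetrasubstituted butenolide; C3 and C4 are untouched.

Step 9
Reactants: 18 butenolide monomer allyl ester
Product: 19 butenolide monomer acid
Conditions: Pd(PPh3)4 (5 mol%), morpholine, THF, rt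
Reagents that add atoms: none
Why: Tsuji–Trost deallylation: zerovalent palladium ionises the allyl ester and morpholine traps the π-allyl complex, which should free the acid under near-neutral conditions without touching the PMB ether or lactone.

Step 10
Reactants: 19 butenolide monomer acid; 16 hydroxy-lactone monomer (allyl ester and PMB ether)
Product: 21 protected dimer (allyl ester and bis-PMB ether), via Yamaguchi mixed anhydride 20 (not isolated)
Conditions: 2,4,6-trichlorobenzoyl chloride, Et3N, THF, rt; then 16, DMAP, toluene, 40 °C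
Reagents that add atoms: none
Why: Yamaguchi esterification through the acylpyridinium of the mixed anhydride is a standard way to acylate hindered alcohols; 16 offers only the equatorial tertiary hydroxyl and 19 only one carboxyl, so no selectivity issue arises and no stereocentre is formed.

Step 11
Reactants: 21 protected dimer (allyl ester and bis-PMB ether)
Product: 22 dimer allyl ester with both CH2OH groups free
Conditions: DDQ, CH2Cl2/pH 7 buffer, 0 °C to rt
Reagents that add atoms: none
Why: Oxidative PMB ether cleavage (benzylic hydride abstraction by DDQ, then hydrolysis of the hemiacetal) should run under neutral conditions that leave the β-acyloxy lactone, the enoates and the allyl ester intact.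

Step 12
Reactants: 22 dimer allyl ester with both CH2OH groups free
Product: 23 CNP0238371.2 (target)
Conditions: Pd(PPh3)4 (5 mol%), morpholine, THF, 0 °C to rt; mild acidic work-up
Reagents that add atoms: none
Why: Tsuji–Trost deallylation should remove the last protecting group without hydrolytic conditions, so the tertiary ester and both lactones should remain.

Compound list
1 | methyl acetoacetate | CC(=O)CC(=O)OC | starting material
2 | 2,2-dimethoxyacetaldehyde | COC(OC)C=O | starting material
3 | methyl 2-acetyl-4,4-dimethoxybut-2-enoate (E/Z mixture) | COC(OC)C=C(C(C)=O)C(=O)OC | intermediate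
4 | 3-methylbutanal (isovaleraldehyde) | CC(C)CC=O | starting material
5 | methyl (3R,4R)-2-acetyl-3-(dimethoxymethyl)-4-formyl-5-methylhexanoate (C2 epimers) | CC(C)[C@@H](C=O)[C@@H](C(OC)OC)C(C(C)=O)C(=O)OC | intermediate (not isolated)
6 | methyl (1S,5S,6R)-6-(dimethoxymethyl)-2-oxo-5-(propan-2-yl)cyclohex-3-ene-1-carboxylate | CC(C)[C@H]1C=CC(=O)[C@@H](C(=O)OC)[C@@H]1C(OC)OC | intermediate
7 | methyl (1S,2R,3R)-2-(dimethoxymethyl)-6-oxo-3-(propan-2-yl)cyclohexane-1-carboxylate | CC(C)[C@H]1CCC(=O)[C@@H](C(=O)OC)[C@@H]1C(OC)OC | intermediate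
8 | methyl (1S,2R,3R)-2-(dimethoxymethyl)-6-methylidene-3-(propan-2-yl)cyclohexane-1-carboxylate | CC(C)[C@H]1CCC(=C)[C@@H](C(=O)OC)[C@@H]1C(OC)OC | intermediate
9 | methyl (1S,2R,3R,6S)-2-(dimethoxymethyl)-6-hydroxy-6-(hydroxymethyl)-3-(propan-2-yl)cyclohexane-1-carboxylate | CC(C)[C@H]1CC[C@@](O)(CO)[C@@H](C(=O)OC)[C@@H]1C(OC)OC | intermediate (not isolated)
10 | (3aS,6R,7R,7aS)-7-(dimethoxymethyl)-3a-hydroxy-6-(propan-2-yl)hexahydro-2-benzofuran-1(3H)-one | CC(C)[C@H]1CC[C@@]2(O)COC(=O)[C@H]2[C@@H]1C(OC)OC | intermediate (not isolated)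
11 | (3aS,4R,5R,7aS)-7a-hydroxy-3-oxo-5-(propan-2-yl)octahydro-2-benzofuran-4-carbaldehyde | CC(C)[C@H]1CC[C@@]2(O)COC(=O)[C@H]2[C@@H]1C=O | intermediate
12 | prop-2-en-1-yl 2-(diethoxyphosphoryl)acetate (allyl diethylphosphonoacetate) | CCOP(=O)(CC(=O)OCC=C)OCC | starting material
13 | formaldehyde (used as paraformaldehyde) | C=O | starting material
14 | (4-methoxyphenyl)methanol | COc1ccc(CO)cc1 | starting material
15 | prop-2-en-1-yl 2-(diethoxyphosphoryl)-3-[(4-methoxyphenyl)methoxy]propanoate (racemic) | CCOP(=O)(OCC)C(COCc1ccc(OC)cc1)C(=O)OCC=C | intermediate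
16 | prop-2-en-1-yl (2E)-3-[(3aS,4S,5R,7aS)-7a-hydroxy-3-oxo-5-(propan-2-yl)octahydro-2-benzofuran-4-yl]-2-{[(4-methoxyphenyl)methoxy]methyl}prop-2-enoate | CC(C)[C@H]1CC[C@@]2(O)COC(=O)[C@H]2[C@@H]1/C=C(\COCc1ccc(OC)cc1)C(=O)OCC=C | intermediate
17 | 7a-O-methanesulfonate of 16 | CC(C)[C@H]1CC[C@@]2(OS(C)(=O)=O)COC(=O)[C@H]2[C@@H]1/C=C(\COCc1ccc(OC)cc1)C(=O)OCC=C | intermediate (not isolated)
18 | prop-2-en-1-yl (2E)-2-{[(4-methoxyphenyl)methoxy]methyl}-3-[(4S,5R)-3-oxo-5-(propan-2-yl)-1,3,4,5,6,7-hexahydro-2-benzofuran-4-yl]prop-2-enoate | CC(C)[C@H]1CCC2=C(C(=O)OC2)[C@@H]1/C=C(\COCc1ccc(OC)cc1)C(=O)OCC=C | intermediate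
19 | (2E)-2-{[(4-methoxyphenyl)methoxy]methyl}-3-[(4S,5R)-3-oxo-5-(propan-2-yl)-1,3,4,5,6,7-hexahydro-2-benzofuran-4-yl]prop-2-enoic acid | CC(C)[C@H]1CCC2=C(C(=O)OC2)[C@@H]1/C=C(\COCc1ccc(OC)cc1)C(=O)O | intermediate
20 | mixed anhydride of 19 with 2,4,6-trichlorobenzoic acid | CC(C)[C@H]1CCC2=C(C(=O)OC2)[C@@H]1/C=C(\COCc1ccc(OC)cc1)C(=O)OC(=O)c1c(Cl)cc(Cl)cc1Cl | intermediate (not isolated)
21 | ester of acid 19 with the tertiary 7a-hydroxyl of 16 (allyl ester, two PMB ethers) | CC(C)[C@H]1CC[C@@]2(OC(=O)/C(=C/[C@H]3C4=C(CC[C@@H]3C(C)C)COC4=O)COCc3ccc(OC)cc3)COC(=O)[C@H]2[C@@H]1/C=C(\COCc1ccc(OC)cc1)C(=O)OCC=C | intermediate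
22 | allyl ester of the target (both CH2OH groups free) | CC(C)[C@H]1CC[C@@]2(OC(=O)/C(=C/[C@H]3C4=C(CC[C@@H]3C(C)C)COC4=O)CO)COC(=O)[C@H]2[C@@H]1/C=C(\CO)C(=O)OCC=C | intermediate
23 | CNP0238371.2: (2E)-3-[(3aS,4S,5R,7aS)-7a-({(2E)-2-(hydroxymethyl)-3-[(4S,5R)-3-oxo-5-(propan-2-yl)-1,3,4,5,6,7-hexahydro-2-benzofuran-4-yl]prop-2-enoyl}oxy)-3-oxo-5-(propan-2-yl)octahydro-2-benzofuran-4-yl]-2-(hydroxymethyl)prop-2-enoic acid | CC(C)[C@H]1CC[C@@]2(OC(=O)/C(=C/[C@H]3C4=C(CC[C@@H]3C(C)C)COC4=O)CO)COC(=O)[C@H]2[C@@H]1/C=C(\CO)C(=O)O | target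

Total step count: 12. Longest linear sequence: 11 steps (steps 1–5 and 7–12; step 6 prepares reagent 15).

Steps most likely to fail

Step 10. The acylation of the hindered tertiary alcohol may be too slow, and the amine bases may meanwhile deconjugate or epimerise the activated acid at its doubly allylic C3–H or eliminate the newly formed β-acyloxy lactone. Fallback (sets out from 15, 16 and 11, returns at 21): the union would be made by olefination instead of esterification. Deallylation of 15 (Pd(PPh3)4, morpholine) would give 2-(diethoxyphosphoryl)-3-[(4-methoxyphenyl)methoxy]propanoic acid F3. This small acid should acylate the tertiary hydroxyl of 16 through its phosphonoketene (DCC, cat. DMAP, CH2Cl2) to give the phosphonate ester F4. Aldehyde 11 would be dehydrated (MsCl, Et3N) to (4R,5R)-3-oxo-5-isopropyl-1,3,4,5,6,7-hexahydro-2-benzofuran-4-carbaldehyde F5, used at once. A Horner–Wadsworth–Emmons reaction of F4 with F5 (LiCl, iPr2NEt, MeCN, 0 °C) should then give 21.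

Step 4. The β-keto ester may enolise and be recovered instead of being methylenated, and the Lewis acidic titanium reagent may cleave the dimethyl acetal.

Step 2. The keto aldehyde may cyclise through oxygen (hemiacetal, then 4H-pyran) rather than through the methyl carbon, or the Michael step may lose diastereocontrol between two branched carbons. Fallback (sets out from 5, isolated after the Michael stage, returns at 7): the aldehyde would be reduced chemoselectively (NaBH4, MeOH, −78 °C) to the primary alcohol methyl (3R,4R)-2-acetyl-3-(dimethoxymethyl)-4-(hydroxymethyl)-5-methylhexanoate F1. This would be converted into the iodide methyl (3S,4R)-2-acetyl-3-(dimethoxymethyl)-4-(iodomethyl)-5-methylhexanoate F2 (I2, PPh3, imidazole). The acetoacetate dianion (NaH, then n-BuLi, THF, −78 to 0 °C) should then close the same C5–C6 bond by intramolecular γ-alkylation and give 7 directly.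

Further compounds
F1 | step 2 | methyl (3R,4R)-2-acetyl-3-(dimethoxymethyl)-4-(hydroxymethyl)-5-methylhexanoate | CC(C)[C@@H](CO)[C@@H](C(OC)OC)C(C(C)=O)C(=O)OC
F2 | step 2 | methyl (3S,4R)-2-acetyl-3-(dimethoxymethyl)-4-(iodomethyl)-5-methylhexanoate | CC(C)[C@@H](CI)[C@@H](C(OC)OC)C(C(C)=O)C(=O)OC
F3 | step 10 | 2-(diethoxyphosphoryl)-3-[(4-methoxyphenyl)methoxy]propanoic acid | CCOP(=O)(OCC)C(COCc1ccc(OC)cc1)C(=O)O
F4 | step 10 | 7a-O-{2-(diethoxyphosphoryl)-3-[(4-methoxyphenyl)methoxy]propanoyl} ester of 16 | CC(C)[C@H]1CC[C@@]2(OC(=O)C(COCc3ccc(OC)cc3)P(=O)(OCC)OCC)COC(=O)[C@H]2[C@@H]1/C=C(\COCc1ccc(OC)cc1)C(=O)OCC=C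
F5 | step 10 | (4R,5R)-3-oxo-5-(propan-2-yl)-1,3,4,5,6,7-hexahydro-2-benzofuran-4-carbaldehyde | CC(C)[C@H]1CCC2=C(C(=O)OC2)[C@@H]1C=O
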